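The earlier runs and the new flask were computed with constants of no real substance, and the scatter is random.

- I start from what is slow: in this flask target falls so gently between 0.500 d and 5.00 d that I read a loss time, the time in which made target shrinks by a factor e, of 15.9 d.

- alder: substrate 0.69 M; gas phase 88 mM (held); the very flask that is asked about, followed so far
- flask: substrate 0.69 M; gas phase 88 mM (held); time 10 d

alder run (percent of the substrate charged)

| time / d | target / % |
|---|---|
| 0.0556 | 49.1 |
| 0.167 | 51.9 |
| 0.500 | 52.0 |
| 1.67 | 47.1 |
| 5.00 | 39.2 |

(standard deviation of a reading: 1 percentage point)

1. time, not beyond 10 d, at which the flask holds most target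
2. the amount of target, in percent of the substrate charged, at that time

- the numbers in the tables scatter with a standard deviation of 1 percentage point
- at the start none of the gas phase is in solution

- Carrying that fall back to zero time gives a plateau of 53.7%, and the first reading's distance below it gives a rise time of 0.0225 d.
- So I take the gain to start at 23.8 d⁻¹ of the charge and to shrink by a factor e each rise time, while the loss runs at 0.0337 d⁻¹.
- The gain must slow by a factor of 706 to meet the loss, which takes 6.56 rise times.
- My peak in this flask is therefore at 0.148 d, holding about 53.2%, well inside the limit of 10 d.
- The forecast says 0.22 d (from 0.1 d to 0.5 d) and 52.5% (from 51% to 54%), with the remark “it is flat between 0.1 and 0.5 d”; its time is later than mine.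
- The flask gives 0.133 d and 52.3%, so the forecast's time is 1.65 times the simulated one, while its height stands within tolerance.

    substrate + target → side product (k = 0.0330 M⁻¹ min⁻¹)
    target → over-reaction product (k = 4.00 × 10⁻⁵ min⁻¹)
    substrate + dissolved gas → target (k = 0.250 M⁻¹ min⁻¹)
    gas phase ⇌ dissolved gas, rate k4*(csat - [dissolved gas]) (kL = 9.70 min⁻¹)

- In this flask substrate, the limiting reagent, fell to 0.207% by 0.133 d; until then substrate with dissolved gas made target, and substrate with target made side product, which reached 47.2%, a percentage in which each side product counts as two. After that, side product stayed at 47.3% while target passed into over-reaction product, which rose from 0.347% to 23.0% by 10.0 d. The loss time carries 52.3% down to 28.1% at 10 d; the flask holds 29.7%.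
- The neighbour charged with 0.41 M peaks at 64.0%, and counting the whole 10 d, the loss time gives 34.1% at the end; the computed amount of target there is 36.3%.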